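**Plan**

1. Retrosynthesis: remove the C17 methylene from C16 and exchange the C14 acetate for a silyl ether; open the lactone at C3–O(C9); undo a 1,2-shift of C14 from C8 back to C15, which turns the bicyclo[2.2.2]octane (C8, C9, C11–C16) into a bicyclo[3.2.1]octane bridgehead carbinol carrying a C8–C9 epoxide; cut C9–C11 (sp2–sp3 coupling) and C8–C15 (aldol) to a ring B keto ester and a 2-siloxy-4-(bromomethyl)cyclopentanone.
2. Forward: ring B (from 2-methylcyclohexenone) and the cyclopentane (from cyclopent-3-enylmethanol) are joined at C8–C15; nickel closes C9–C11 to the bicyclo[3.2.1]octene; epoxidation and the 1,2-shift give the bicyclo[2.2.2]octane; the δ-lactone closes next; the C14 acetate and the C16 methylene come last.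
3. Enabling feature: the C15 ketone flanked by quaternary C8, with the tertiary C9–O one carbon further, inside the bicyclo[2.2.2]octane fused to ring B, is the β-oxy ketone that an α-hydroxy epoxide leaves after a semipinacol shift.
4. Stereochemistry: C5 from a catalytic asymmetric conjugate addition; C10 by Michael addition anti to the isopropenyl group; C12 and C14 from a desymmetrised meso diol; C15 (temporary) by aldol attack anti to the siloxy group; C8 and C9 from the face of the directed epoxidation followed by anti migration.
5. Numbering (atisane): C5 = CH bearing isopropenyl, C10 = quaternary C bearing the C20 methyl and the C1–C2–C3 chain, C8/C12 = bridgeheads, C9 = lactone carbinol carbon, C14 = CH–O, C15 = C=O, C16 = methylene-bearing carbon, C17 = exocyclic CH2.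

Key step: step 12

Assumption: the sense of induction of the chiral silylation catalyst in step 5 is not predicted here; the antipode named is taken to give the configuration drawn, and the other antipode is used if it does not. The chiral ligand in step 1 is used as the enantiomer that delivers the drawn configuration of 4.

**Route**

Step 1
Reactants: 1 2-methylcyclohex-2-en-1-one; 2 isopropenylmagnesium bromide
Product: 4 (3R)-2-methyl-3-(prop-1-en-2-yl)cyclohexan-1-one (C2 epimers), via bromomagnesium enolate 3 (not isolated)
Conditions: CuBr·SMe2 (5 mol %), the appropriate enantiomer of 1-[2-(diphenylphosphino)ferrocenyl]ethyldicyclohexylphosphine (Josiphos, 6 mol %), t-BuOMe, −78 °C; aq NH4Cl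
Reagents that add atoms: none
Why: Copper-catalysed asymmetric conjugate addition of a Grignard reagent to a cyclic enone, in which the chiral diphosphine–copper complex delivers the isopropenyl group to one face of the β-carbon and so sets C5, while the α-carbon (future C10) is left as a mixture because it is reset in step 2.

Step 2
Reactants: 4 (3R)-2-methyl-3-(prop-1-en-2-yl)cyclohexan-1-one; 5 methyl acrylate
Product: 6 methyl 3-[(1S,6S)-1-methyl-2-oxo-6-(prop-1-en-2-yl)cyclohexyl]propanoate
Conditions: t-BuOK (10 mol %), t-BuOH/THF, 0 °C → rt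
Reagents that add atoms: none
Why: Base-catalysed Michael addition through the more substituted (thermodynamic) enolate of a 2-alkylcyclohexanone should give the 2,2-disubstituted ketone, and the acrylate should enter anti to the neighbouring isopropenyl group, which sets C10 with the methyl cis and the propanoate chain trans to isopropenyl.

Step 3
Reactants: 7 cyclopent-3-en-1-ylmethanol
Product: 8 4-(bromomethyl)cyclopent-1-ene
Conditions: CBr4, PPh3, CH2Cl2, 0 °C
Reagents that add atoms: carbon tetrabromide, BrC(Br)(Br)Br
Why: Appel bromination of a primary alcohol under neutral conditions that leave the ring alkene untouched.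

Step 4
Reactants: 8 4-(bromomethyl)cyclopent-1-ene
Product: 9 meso-(1R,2S,4s)-4-(bromomethyl)cyclopentane-1,2-diol (cis-diol trans to CH2Br)
Conditions: OsO4 (2 mol %), N-methylmorpholine N-oxide, acetone/H2O, 0 °C → rt
Reagents that add atoms: osmium tetroxide (oxygen carrier), O=[Os](=O)(=O)=O; N-methylmorpholine N-oxide, C[N+]1([O-])CCOCC1; water, O
Why: Catalytic osmium tetroxide syn-dihydroxylation, in which the reagent should approach the cyclopentene anti to the bromomethyl group and give mainly the meso diol with both hydroxyls trans to C11, the minor all-cis diol being removed by chromatography.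

Step 5
Reactants: 9 meso-4-(bromomethyl)cyclopentane-1,2-diol
Product: 10 (1R,2S,4R)-4-(bromomethyl)-2-[(tert-butyldimethylsilyl)oxy]cyclopentan-1-ol
Conditions: TBSCl, iPr2NEt, (R)-N-[(S)-3,3-dimethylbutan-2-yl]-3,3-dimethyl-2-{[(1-methylimidazol-2-yl)methyl]amino}butanamide (20 mol %), THF, −40 °C
Reagents that add atoms: tert-butyldimethylsilyl chloride, CC(C)(C)[Si](C)(C)Cl
Why: Catalytic enantioselective monosilylation (desymmetrisation) of a meso 1,2-diol by a hydrogen-bonding amino amide that carries an N-methylimidazole Lewis base, in which the catalyst selects the hydroxyl on the future C14 and thereby fixes C14 and, through the trans relationship made in step 4, C12.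

Step 6
Reactants: 10 (1R,2S,4R)-4-(bromomethyl)-2-[(tert-butyldimethylsilyl)oxy]cyclopentan-1-ol
Product: 11 (2S,4S)-4-(bromomethyl)-2-[(tert-butyldimethylsilyl)oxy]cyclopentan-1-one
Conditions: DMP (1,1,1-triacetoxy-1,1-dihydro-1,2-benziodoxol-3(1H)-one), CH2Cl2, 0 °C → rt
Reagents that add atoms: none
Why: Hypervalent-iodine oxidation of the remaining secondary alcohol under non-basic conditions should give the α-siloxy ketone without epimerising C14 or touching the primary bromide.

Step 7
Reactants: 6 methyl 3-[(1S,6S)-1-methyl-2-oxo-6-(prop-1-en-2-yl)cyclohexyl]propanoate; 11 (2S,4S)-4-(bromomethyl)-2-[(tert-butyldimethylsilyl)oxy]cyclopentan-1-one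
Product: 14 C8–C15 aldol adduct as its C15 trimethylsilyl ether (C15–OTMS cis to C14–OTBS; C8 cis to CH2Br), via lithium enolate 12 (not isolated), via lithium aldolate 13 (not isolated)
Conditions: LiN(iPr)2, THF, −78 °C; 11, −78 °C; TMSOTf, −78 °C; aq NaHCO3
Reagents that add atoms: trimethylsilyl trifluoromethanesulfonate, C[Si](C)(C)OS(=O)(=O)C(F)(F)F
Why: Kinetic deprotonation at C8 (the only enolisable position of the ketone, C10 being quaternary) and aldol addition of the lithium enolate to the inductively activated α-siloxy ketone, with the aldolate silylated cold to block retro-aldol cleavage; the enolate should attack C15 anti to the adjacent OTBS group, which places C8 cis to the bromomethyl carbon as the later ring closure requires, and the new C8 centre (expected anti to the axial C20 methyl) is erased in step 8.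

Step 8
Reactants: 14 aldol adduct C15 trimethylsilyl ether
Product: 16 C9 enol triflate with the C8=C9 double bond, via potassium enolate 15 (not isolated)
Conditions: KN(SiMe3)2 added to 14 and N-(5-chloropyridin-2-yl)bis(trifluoromethanesulfonimide), THF, −78 °C
Reagents that add atoms: N-(5-chloropyridin-2-yl)bis(trifluoromethanesulfonimide), FC(F)(F)S(=O)(=O)N(c1ccc(Cl)cn1)S(=O)(=O)C(F)(F)F
Why: Enolate O-triflation, in which C8–H is the only α-hydrogen of the C9 ketone so that the tetrasubstituted enol triflate can form in one regiochemistry only, and adding the base in the presence of the triflating agent keeps the enolate short-lived (no loss of the β-siloxy group, no C-alkylation by the bromide).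

Step 9
Reactants: 16 C9 enol triflate
Product: 17 tricyclic bicyclo[3.2.1]oct-2-ene with C15–OTMS (C8=C9 shared with ring B)
Conditions: NiBr2·DME (10 mol %), 4,4'-di-tert-butyl-2,2'-bipyridine (12 mol %), Mn powder, NaI (25 mol %), DMA, 40 °C, 0.02 M
Reagents that add atoms: none
Why: Nickel-catalysed reductive cross-electrophile coupling of an alkenyl triflate with a primary alkyl bromide, run intramolecularly at high dilution, in which the C11 radical is captured by the alkenylnickel at C9 and reductive elimination closes the six-membered ring with the double bond fixed at C8=C9.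

Step 10
Reactants: 17 tricyclic alkene with C15–OTMS
Product: 18 tricyclic bridgehead allylic alcohol (C15–OH; C8=C9; C14–OTBS)
Conditions: K2CO3 (20 mol %), MeOH, 0 °C → rt
Reagents that add atoms: none
Why: Mild methanolysis should remove the trimethylsilyl ether selectively in the presence of the secondary TBS ether and the methyl ester.

Step 11
Reactants: 18 tricyclic bridgehead allylic alcohol
Product: 19 C8–C9 epoxy carbinol (epoxide syn to C16 and anti to the C20 methyl)
Conditions: VO(acac)2 (5 mol %), t-BuOOH (decane), CH2Cl2, 0 °C
Reagents that add atoms: tert-butyl hydroperoxide, CC(C)(C)OO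
Why: Vanadium-catalysed hydroxyl-directed epoxidation of an allylic alcohol, which leaves the isopropenyl group alone and should deliver oxygen to the face syn to the one-carbon bridge C16, towards which the bridgehead hydroxyl leans and which is anti to both the pseudoaxial C20 methyl and the C13–C14 bridge, so setting C8 and C9.

Step 12
Reactants: 19 C8–C9 epoxy carbinol
Product: 20 9-hydroxy-15-oxo bicyclo[2.2.2]octane ketol (methyl ester; C14–OTBS)
Conditions: BF3·OEt2 (1.1 equiv), CH2Cl2, −78 °C; Et3N, −78 °C
Reagents that add atoms: none
Why: BF3 binds the epoxide oxygen and the C8–O bond ionises while the antiperiplanar C15–C14 σ-bond slides to C8 and the carbinol oxygen closes down to the C15 ketone, so that C8–C14 forms as C15–C14 breaks and the oxygen stays on C9 as the boron alkoxide. The closest known reaction is the Lewis-acid semipinacol rearrangement of 2,3-epoxy alcohols with a tertiary carbinol. No ring is closed by cyclisation: the 1,2-shift enlarges the five-membered ring C15–C14–C13–C12–C16 by insertion of C8 and shrinks the seven-membered ring C15–C8–C9–C11–C12–C13–C14 by loss of C15, which together make the bicyclo[2.2.2]octane. The new quaternary stereocentre C8 is formed with inversion (C14 enters anti to the departing oxygen) and is therefore dictated by the epoxide configuration of step 11, while C9 keeps its oxygen and configuration and C14 migrates with retention. The step needs C8–O rather than C9–O cleavage and C14 rather than C16 migration: only a cation developing at C8 is quenched by the adjacent carbinol, and with the epoxide syn to the one-carbon bridge the C15–C14 bond is antiperiplanar to C8–O whereas C15–C16 is gauche. Low temperature and a non-nucleophilic solvent should hold back elimination and hydride shift, and the oxygen lone pair on C14 should help rather than hinder the shift of this carbon.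

Step 13
Reactants: 20 9-hydroxy-15-oxo ketol
Product: 21 C3–O–C9 δ-lactone with C14–OTBS (14-deacetyl-14-O-TBS-17-norcrotobarin)
Conditions: camphor-10-sulfonic acid (20 mol %), toluene, 50 °C
Reagents that add atoms: none
Why: Acid-catalysed intramolecular transesterification, in which the axial C9 hydroxyl and the equatorial propanoate chain on C10 are gauche so that the δ-lactone should close readily, and which also masks the β-hydroxy ketone against retro-aldol cleavage.

Step 14
Reactants: 21 δ-lactone with C14–OTBS
Product: 22 14-deacetyl-17-norcrotobarin (C14–OH)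
Conditions: HF·pyridine, pyridine/THF, 0 °C → rt
Reagents that add atoms: none
Why: Fluoride cleavage of the silyl ether under buffered acidic conditions that should neither open the lactone nor trigger retro-aldol cleavage of the C14 β-hydroxy ketone.

Step 15
Reactants: 22 14-deacetyl-17-norcrotobarin
Product: 23 17-norcrotobarin (C14–OAc; C16 = CH2)
Conditions: Ac2O, pyridine, 4-(dimethylamino)pyridine (10 mol %), CH2Cl2, rt
Reagents that add atoms: acetic anhydride, CC(=O)OC(C)=O
Why: Acetylation of a hindered secondary alcohol under nucleophilic catalysis, mild enough to leave the β-hydroxy ketone intact until it is capped.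

Step 16
Reactants: 23 17-norcrotobarin
Product: 25 16-(dimethylaminomethyl) ketone (Mannich base; C16 epimers), via trimethylsilyl enol ether 24 (not isolated)
Conditions: TMSOTf, Et3N, CH2Cl2, 0 °C; Me2N=CH2 I, rt; aq NaHCO3
Reagents that add atoms: dimethylmethyleneammonium iodide, C=[N+](C)C.[I-]
Why: Soft enolisation of the ketone, which can only enolise towards C16 because C8 is quaternary and is silylated far faster than the lactone or the acetate, followed by Mannich reaction of the silyl enol ether with the preformed iminium salt; the new C16 centre is not controlled and is removed in step 17.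

Step 17
Reactants: 25 16-(dimethylaminomethyl) ketone
Product: 27 crotobarin, via trimethylammonium iodide 26 (not isolated)
Conditions: MeI, CH2Cl2, rt; aq NaHCO3, rt
Reagents that add atoms: none
Why: Exhaustive N-methylation and base-induced β-elimination of trimethylamine from the β-ammonio ketone should unveil the α-methylene ketone under conditions that spare the acetate and the lactone.

**Compound list**

1 | 2-methylcyclohex-2-en-1-one | CC1=CCCCC1=O | starting material
2 | isopropenylmagnesium bromide | CC(=C)[Mg]Br | starting material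
3 | bromomagnesium enolate of 4 | Br[Mg]OC1=C(C)[C@H](C(=C)C)CCC1 | intermediate
4 | (3R)-2-methyl-3-(prop-1-en-2-yl)cyclohexan-1-one (C2 epimers) | O=C1CCC[C@@H](C(=C)C)C1C | intermediate
5 | methyl acrylate | C=CC(=O)OC | starting material
6 | methyl 3-[(1S,6S)-1-methyl-2-oxo-6-(prop-1-en-2-yl)cyclohexyl]propanoate | O=C1CCC[C@@H](C(=C)C)[C@]1(C)CCC(=O)OC | intermediate
7 | cyclopent-3-en-1-ylmethanol | OCC1CC=CC1 | starting material
8 | 4-(bromomethyl)cyclopent-1-ene | BrCC1CC=CC1 | intermediate
9 | meso-(1R,2S,4s)-4-(bromomethyl)cyclopentane-1,2-diol (cis-diol trans to CH2Br) | O[C@@H]1C[C@@H](CBr)C[C@@H]1O | intermediate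
10 | (1R,2S,4R)-4-(bromomethyl)-2-[(tert-butyldimethylsilyl)oxy]cyclopentan-1-ol | O[C@@H]1C[C@@H](CBr)C[C@@H]1O[Si](C)(C)C(C)(C)C | intermediate
11 | (2S,4S)-4-(bromomethyl)-2-[(tert-butyldimethylsilyl)oxy]cyclopentan-1-one | O=C1C[C@@H](CBr)C[C@@H]1O[Si](C)(C)C(C)(C)C | intermediate
12 | lithium enolate of 6 (C8=C9–OLi) | [Li]OC1=CCC[C@@H](C(=C)C)[C@]1(C)CCC(=O)OC | intermediate
13 | lithium aldolate (C15–OLi; expected C8 epimer) | O=C1[C@H]([C@@]2(O[Li])C[C@@H](CBr)C[C@@H]2O[Si](C)(C)C(C)(C)C)CC[C@@H](C(=C)C)[C@]1(C)CCC(=O)OC | intermediate
14 | aldol adduct of 6 and 11 as C15 trimethylsilyl ether (C15–OTMS cis to C14–OTBS, trans to CH2Br; expected C8 epimer, inconsequential) | O=C1[C@H]([C@@]2(O[Si](C)(C)C)C[C@@H](CBr)C[C@@H]2O[Si](C)(C)C(C)(C)C)CC[C@@H](C(=C)C)[C@]1(C)CCC(=O)OC | intermediate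
15 | potassium enolate of 14 (C8=C9–OK) | [K]OC1=C([C@@]2(O[Si](C)(C)C)C[C@@H](CBr)C[C@@H]2O[Si](C)(C)C(C)(C)C)CC[C@@H](C(=C)C)[C@]1(C)CCC(=O)OC | intermediate
16 | C9 enol triflate (C8=C9) | FC(F)(F)S(=O)(=O)OC1=C([C@@]2(O[Si](C)(C)C)C[C@@H](CBr)C[C@@H]2O[Si](C)(C)C(C)(C)C)CC[C@@H](C(=C)C)[C@]1(C)CCC(=O)OC | intermediate
17 | tricyclic bicyclo[3.2.1]oct-2-ene, C15–OTMS, C14–OTBS, methyl ester | C1[C@]2(O[Si](C)(C)C)C3=C([C@@](C)(CCC(=O)OC)[C@H](C(=C)C)CC3)C[C@H]1C[C@@H]2O[Si](C)(C)C(C)(C)C | intermediate
18 | tricyclic bridgehead allylic alcohol (C15–OH, C8=C9) | C1[C@]2(O)C3=C([C@@](C)(CCC(=O)OC)[C@H](C(=C)C)CC3)C[C@H]1C[C@@H]2O[Si](C)(C)C(C)(C)C | intermediate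
19 | bicyclo[3.2.1] bridgehead carbinol with C8–C9 epoxide (syn to C16) | C1[C@]2(O)[C@@]34CC[C@@H](C(=C)C)[C@](C)(CCC(=O)OC)[C@@]3(O4)C[C@H]1C[C@@H]2O[Si](C)(C)C(C)(C)C | intermediate
20 | 9-hydroxy-15-oxo bicyclo[2.2.2]octane ketol (methyl ester, C14–OTBS) | C1C(=O)[C@]23CC[C@@H](C(=C)C)[C@](C)(CCC(=O)OC)[C@@]2(O)C[C@H]1C[C@@H]3O[Si](C)(C)C(C)(C)C | intermediate
21 | 14-deacetyl-14-O-TBS-17-norcrotobarin (δ-lactone) | C1C(=O)[C@]23CC[C@@H](C(=C)C)[C@]4(C)CCC(=O)O[C@@]42C[C@H]1C[C@@H]3O[Si](C)(C)C(C)(C)C | intermediate
22 | 14-deacetyl-17-norcrotobarin | C1C(=O)[C@]23CC[C@@H](C(=C)C)[C@]4(C)CCC(=O)O[C@@]42C[C@H]1C[C@@H]3O | intermediate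
23 | 17-norcrotobarin | C1C(=O)[C@]23CC[C@@H](C(=C)C)[C@]4(C)CCC(=O)O[C@@]42C[C@H]1C[C@@H]3OC(C)=O | intermediate
24 | C15 trimethylsilyl enol ether of 23 (C15=C16) | C1=C(O[Si](C)(C)C)[C@]23CC[C@@H](C(=C)C)[C@]4(C)CCC(=O)O[C@@]42C[C@H]1C[C@@H]3OC(C)=O | intermediate
25 | 16-(dimethylaminomethyl)-17-norcrotobarin (C16 epimers) | CN(C)CC1C(=O)[C@]23CC[C@@H](C(=C)C)[C@]4(C)CCC(=O)O[C@@]42C[C@H]1C[C@@H]3OC(C)=O | intermediate
26 | trimethylammonium iodide of 25 | C[N+](C)(C)CC1C(=O)[C@]23CC[C@@H](C(=C)C)[C@]4(C)CCC(=O)O[C@@]42C[C@H]1C[C@@H]3OC(C)=O.[I-] | intermediate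
27 | crotobarin | C=C1C(=O)[C@]23CC[C@@H](C(=C)C)[C@]4(C)CCC(=O)O[C@@]42C[C@H]1C[C@@H]3OC(C)=O | target

**Step count and risks**

Total steps: 17. Longest linear sequence: 15 steps (steps 3–17, from cyclopent-3-en-1-ylmethanol); the ring B branch (steps 1–2) joins at step 7.

Steps most likely to fail:

Step 8 (enol triflate). Deprotonation of the hindered C8 methine may be slow, so that the base attacks the position α to the ester instead. The enolate, once formed, may expel the C15 siloxy group or be C-alkylated by the bromide before it is triflated. The fallback sets out from 14 and avoids a strong base. TMSOTf/Et3N in CH2Cl2 at 0 °C should enolise only the ketone, and only towards C8, to give the tetrasubstituted trimethylsilyl enol ether F1. Nonafluorobutanesulfonyl fluoride with catalytic tetrabutylammonium difluorotriphenylsilicate in THF should then exchange the enol silyl group, which is far more fluoride-labile than the two alkyl silyl ethers, for the sulfonyl group and give the alkenyl nonaflate F2. F2 takes the place of 16 in the nickel cyclisation and the route is rejoined at 17.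

Step 9 (nickel ring closure). Reduction of the carbon–bromine or carbon–triflate bond may outrun ring closure, the alkylnickel may lose a β-hydride, or capture of the C11 radical at the hindered tetrasubstituted alkenyl centre may be too slow. The fallback sets out from 16 and replaces the radical cross-electrophile manifold by a polar coupling with a preformed nucleophile. Zinc dust activated with LiCl (THF, 50 °C) should insert into the C11–Br bond to give the alkylzinc bromide F3, and Pd(PPh3)4 should then close C9–C11 by an intramolecular Negishi coupling. The route is rejoined at 17.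

Step 7 (aldol union). Proton transfer from the enolisable cyclopentanone to the enolate, reversal of the ketone–ketone aldol before silylation, or loss of facial selectivity at C15 may lower the yield of the usable diastereomer. The fallback sets out from 6 and exchanges the basic metal enolate for a Lewis-acid-mediated Mukaiyama aldol. LiN(iPr)2/TMSCl should give the trimethylsilyl enol ether F4. TiCl4 in CH2Cl2 at −78 °C should activate ketone 11 towards F4 and give, after aqueous work-up, the β-hydroxy ketone F5 without any basic species present. TMSOTf/2,6-lutidine at −78 °C then silylates the tertiary hydroxyl and the route is rejoined at 14.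

**Further compounds**

F1 | step 8 | tetrasubstituted trimethylsilyl enol ether of 14 (C8=C9–OTMS) | C[Si](C)(C)OC1=C([C@@]2(O[Si](C)(C)C)C[C@@H](CBr)C[C@@H]2O[Si](C)(C)C(C)(C)C)CC[C@@H](C(=C)C)[C@]1(C)CCC(=O)OC
F2 | step 8 | C9 alkenyl nonaflate (C8=C9) | FC(F)(F)C(F)(F)C(F)(F)C(F)(F)S(=O)(=O)OC1=C([C@@]2(O[Si](C)(C)C)C[C@@H](CBr)C[C@@H]2O[Si](C)(C)C(C)(C)C)CC[C@@H](C(=C)C)[C@]1(C)CCC(=O)OC
F3 | step 9 | C11 alkylzinc bromide of enol triflate 16 | FC(F)(F)S(=O)(=O)OC1=C([C@@]2(O[Si](C)(C)C)C[C@@H](C[Zn]Br)C[C@@H]2O[Si](C)(C)C(C)(C)C)CC[C@@H](C(=C)C)[C@]1(C)CCC(=O)OC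
F4 | step 7 | trimethylsilyl enol ether of 6 (C8=C9–OTMS) | C[Si](C)(C)OC1=CCC[C@@H](C(=C)C)[C@]1(C)CCC(=O)OC
F5 | step 7 | free C15 β-hydroxy ketone (aldol adduct of 6 and 11) | O=C1[C@H]([C@@]2(O)C[C@@H](CBr)C[C@@H]2O[Si](C)(C)C(C)(C)C)CC[C@@H](C(=C)C)[C@]1(C)CCC(=O)OC
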